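**Retrosynthetic overview**
1. Target acid ⇐ 19-(furan-2-yl)nonadec-5-ynal by mild aldehyde oxidation.
2. Key step: the C5≡C6 alkyne and the C1 carbonyl are unveiled together by Eschenmoser–Tanabe ring fragmentation of a 2-alkyl-2,3-epoxycyclohexanone, so no acetylide alkylation is used.
3. The 2-alkylcyclohex-2-enone ⇐ B-alkyl Suzuki–Miyaura coupling of 2-iodocyclohex-2-en-1-one with the 9-BBN adduct of 2-(tridec-12-en-1-yl)furan.
4. That alkene ⇐ furan + 1,10-dibromodecane + allylmagnesium bromide.
5. Rings: none is formed. The furan is bought intact and carried through; the six-membered ring is bought as a sacrificial template and opened in the key step.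

Assumption: the target has no stereocentre and no stereogenic double bond, so "single enantiomer" reduces to the constitution; the epoxide stereocentres made in step 4 are racemic and are destroyed in step 5.
Assumption: 2-iodocyclohex-2-en-1-one is taken as a catalogue compound.

**Step 1**
Reactants: 1 furan; 2 1,10-dibromodecane
Product: 4 2-(10-bromodecyl)furan, via 2-furyllithium 3 (not isolated)
Conditions: n-BuLi (1.0 equiv), 1 (1.3 equiv), THF, –78 → 0 °C, 1 h; then 2 (3.0 equiv), THF, –78 °C → rt, 16 h; excess 2 distilled off
Reagents that add atoms: n-butyllithium, [Li]CCCC (its lithium is kept only in intermediate 3; nothing from it remains in 4)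
Why: Furan is lithiated cleanly at C2 (α-metalation), and 2-furyllithium displaces one bromide of the primary dibromide in an SN2 alkylation, the threefold excess of 2 suppressing double substitution.

**Step 2**
Reactants: 4 2-(10-bromodecyl)furan
Product: 5 2-(tridec-12-en-1-yl)furan
Conditions: allylmagnesium bromide (1.5 equiv, 1.0 M in Et2O), Li2CuCl4 (3 mol%), THF, –20 °C → rt, 4 h
Reagents that add atoms: allylmagnesium bromide, C=CC[Mg]Br
Why: Kochi-type copper-catalysed sp3–sp3 Grignard cross-coupling of an unhindered primary bromide with the very reactive allyl Grignard reagent is fast and leaves the furan untouched.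

**Step 3**
Reactants: 5 2-(tridec-12-en-1-yl)furan (1.2 equiv); 6 2-iodocyclohex-2-en-1-one (1.0 equiv)
Product: 8 2-[13-(furan-2-yl)tridecyl]cyclohex-2-en-1-one, via B-alkyl-9-BBN 7 (not isolated)
Conditions: 9-BBN (1.25 equiv), THF, 0 °C → rt, 4 h; then 6, PdCl2(dppf) (5 mol%), AsPh3 (5 mol%), Cs2CO3 (2 equiv), DMF/THF/H2O, rt, 12 h
Reagents that add atoms: 9-borabicyclo[3.3.1]nonane, B1C2CCCC1CCC2 (its boron and carbons are kept only in intermediate 7)
Why: 9-BBN hydroborates the terminal alkene anti-Markovnikov without touching the furan, and B-alkyl Suzuki–Miyaura coupling with an α-iodoenone (oxidative addition of zerovalent palladium into the vinylic C–I bond, base-assisted transmetalation, reductive elimination) is an established route to 2-alkylcycloalk-2-enones.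

**Step 4**
Reactants: 8 2-[13-(furan-2-yl)tridecyl]cyclohex-2-en-1-one
Product: 9 1-[13-(furan-2-yl)tridecyl]-7-oxabicyclo[4.1.0]heptan-2-one (racemic, cis-fused epoxide)
Conditions: 30% aq. H2O2 (4 equiv), NaOH (0.3 equiv), MeOH/THF (3:1), 0 °C → rt, 6 h
Reagents that add atoms: hydrogen peroxide, OO
Why: Weitz–Scheffer nucleophilic epoxidation (conjugate addition of hydroperoxide anion, then closure of the enolate onto the O–O bond) oxidises only the electron-poor enone C=C and spares the electron-rich furan; the two new stereocentres form as the necessarily cis-fused epoxide in racemic form and both are erased in step 5.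

**Step 5**
Reactants: 9 1-[13-(furan-2-yl)tridecyl]-7-oxabicyclo[4.1.0]heptan-2-one
Product: 11 19-(furan-2-yl)nonadec-5-ynal, via tosylhydrazone 10 (not isolated)
Conditions: TsNHNH2 (1.05 equiv), CH2Cl2/AcOH (1:1), –20 °C, 2 h → rt, 3 h
Reagents that add atoms: p-toluenesulfonyl hydrazide, Cc1ccc(cc1)S(=O)(=O)NN (its atoms are kept only in intermediate 10)
Why: Eschenmoser–Tanabe fragmentation: the tosylhydrazone opens its epoxide to an alkoxy azoalkene that collapses in a Grob-type fragmentation, expelling N2 and sulfinate, cleaving the bond between the two former epoxide carbons and giving the internal alkyne and the aldehyde in one operation, with acetic acid too weak to harm the 2-alkylfuran.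

**Step 6**
Reactants: 11 19-(furan-2-yl)nonadec-5-ynal
Product: 13 19-(furan-2-yl)nonadec-5-ynoic acid, via sodium carboxylate 12 (not isolated)
Conditions: Ag2O (1.5 equiv), NaOH (4 equiv), EtOH/H2O (1:1), rt, 3 h; filter; then 1 M HCl to pH 3, 0 °C
Reagents that add atoms: Ag2O, [Ag+].[Ag+].[O-2]; sodium hydroxide, [Na+].[OH-] (the new carboxyl oxygen comes from the oxide/hydroxide pool of these two; sodium is kept only in intermediate 12)
Why: Tollens-type oxidation of the aldehyde hydrate by monovalent silver in alkali is chemoselective for CHO and tolerates furans (furfural gives furoic acid this way) and internal alkynes, and brief cold acidification of the carboxylate frees the target, which has no stereocentre.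

**Compound list**
1 | furan | c1ccoc1 | starting material
2 | 1,10-dibromodecane | BrCCCCCCCCCCBr | starting material
3 | 2-furyllithium (not isolated) | [Li]c1ccco1 | intermediate
4 | 2-(10-bromodecyl)furan | BrCCCCCCCCCCc1ccco1 | intermediate
5 | 2-(tridec-12-en-1-yl)furan | C=CCCCCCCCCCCCc1ccco1 | intermediate
6 | 2-iodocyclohex-2-en-1-one | O=C1CCCC=C1I | starting material
7 | 9-[13-(furan-2-yl)tridecyl]-9-borabicyclo[3.3.1]nonane (not isolated) | c1coc(CCCCCCCCCCCCCB2C3CCCC2CCC3)c1 | intermediate
8 | 2-[13-(furan-2-yl)tridecyl]cyclohex-2-en-1-one | O=C1CCCC=C1CCCCCCCCCCCCCc1ccco1 | intermediate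
9 | 1-[13-(furan-2-yl)tridecyl]-7-oxabicyclo[4.1.0]heptan-2-one (racemic, cis-fused epoxide) | O=C1CCCC2OC12CCCCCCCCCCCCCc1ccco1 | intermediate
10 | p-toluenesulfonylhydrazone of 9 (racemic, not isolated) | Cc1ccc(cc1)S(=O)(=O)NN=C1CCCC2OC12CCCCCCCCCCCCCc1ccco1 | intermediate
11 | 19-(furan-2-yl)nonadec-5-ynal | O=CCCCC#CCCCCCCCCCCCCCc1ccco1 | intermediate
12 | sodium 19-(furan-2-yl)nonadec-5-ynoate (not isolated) | [Na+].[O-]C(=O)CCCC#CCCCCCCCCCCCCCc1ccco1 | intermediate
13 | 19-(furan-2-yl)nonadec-5-ynoic acid | O=C(O)CCCC#CCCCCCCCCCCCCCc1ccco1 | target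

**Total step count:** 6. **Longest linear sequence:** 6 steps (1 → 4 → 5 → 8 → 9 → 11 → 13).

**Three steps most likely to fail**

Step 5 (fragmentation) is the riskiest. The aldehyde product can be intercepted by unreacted hydrazide, and the epoxide and furan sit in an acidic medium. The fallback sets out from 9 and comes back at 11, replacing the hydrazone fragmentation by an anionic fragmentation of a vinylogous acyl triflate. Pd(PPh3)4 (5 mol%) with dppe in toluene at 100 °C isomerises the epoxy ketone (oxidative addition of zerovalent palladium into the Cα–O bond, then β-hydride elimination) to 2-[13-(furan-2-yl)tridecyl]cyclohexane-1,3-dione F1. Tf2O and pyridine in CH2Cl2 at –78 °C give 2-[13-(furan-2-yl)tridecyl]-3-oxocyclohex-1-en-1-yl trifluoromethanesulfonate F2. LiBHEt3 (2.2 equiv) in THF, –78 °C → rt, adds hydride to the ketone; on warming the alkoxide undergoes Grob-type C–C cleavage with loss of triflate to give 11 in the flask, which the second equivalent reduces to 19-(furan-2-yl)nonadec-5-yn-1-ol F3 after aqueous work-up. Dess–Martin periodinane with NaHCO3 in CH2Cl2 returns 11.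

Step 3 (fragment union) is second. The α-iodoenone is base-sensitive, and the alkylborane can be lost to protodeboronation or β-hydride elimination. The fallback sets out from 5 and comes back at 13, giving up the ring template for a conventional acetylide alkylation. Hydroboration of 5 with 9-BBN (to 7) and oxidation with NaOH/H2O2 give 13-(furan-2-yl)tridecan-1-ol F4. PPh3, I2 and imidazole in CH2Cl2 at 0 °C give 2-(13-iodotridecyl)furan F5. Hex-5-ynoic acid with n-BuLi (2.1 equiv) in THF/HMPA at –78 → 0 °C gives lithium 6-lithiohex-5-ynoate F6, which F5 alkylates at the acetylide carbon to lithium 19-(furan-2-yl)nonadec-5-ynoate F7. Acidification with 1 M HCl gives 13.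

Step 6 (oxidation) is third. The furan is oxidant-sensitive, and silver can bind the alkyne and slow the reaction. The fallback sets out from 11 and comes back at 12, using organocatalytic oxidative esterification instead of a metal oxidant. A triazolium NHC precatalyst (5 mol%), DBU and 3,3',5,5'-tetra-tert-butyl-4,4'-diphenoquinone (1.1 equiv) in THF/MeOH at rt convert the aldehyde through an acyl azolium into methyl 19-(furan-2-yl)nonadec-5-ynoate F8. NaOH in THF/MeOH/H2O saponifies it to 12, which is acidified as in step 6.

**Further compounds**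
F1 | step 5 | 2-[13-(furan-2-yl)tridecyl]cyclohexane-1,3-dione | O=C1CCCC(=O)C1CCCCCCCCCCCCCc1ccco1
F2 | step 5 | 2-[13-(furan-2-yl)tridecyl]-3-oxocyclohex-1-en-1-yl trifluoromethanesulfonate | O=C1CCCC(OS(=O)(=O)C(F)(F)F)=C1CCCCCCCCCCCCCc1ccco1
F3 | step 5 | 19-(furan-2-yl)nonadec-5-yn-1-ol | OCCCCC#CCCCCCCCCCCCCCc1ccco1
F4 | step 3 | 13-(furan-2-yl)tridecan-1-ol | OCCCCCCCCCCCCCc1ccco1
F5 | step 3 | 2-(13-iodotridecyl)furan | ICCCCCCCCCCCCCc1ccco1
F6 | step 3 | lithium 6-lithiohex-5-ynoate | [Li+].[O-]C(=O)CCCC#C[Li]
F7 | step 3 | lithium 19-(furan-2-yl)nonadec-5-ynoate | [Li+].[O-]C(=O)CCCC#CCCCCCCCCCCCCCc1ccco1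
F8 | step 6 | methyl 19-(furan-2-yl)nonadec-5-ynoate | COC(=O)CCCC#CCCCCCCCCCCCCCc1ccco1
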